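(The numbers in the tables stem from a simulated flask with constants of no real substance; scatter was added.)

- Take the small charge in Wednesday's flask: 0.40 M of starting material against 0.250 M of protic impurity, and you want this flask ranked with the others.

| flask | starting material | protic impurity | free catalyst | remark | time |
|---|---|---|---|---|---|
| south-east | 1.7 M | 0.052 M | 5 mol% | run made earlier |  |
| south | 1.7 M | 0.33 M | 5 mol% | run made earlier |  |
| north-east | 1.7 M | 0.34 M | 3 mol% | run made earlier |  |
| Wednesday's | 0.40 M | 0.250 M | 5 mol% |  | 2.5 min |
| Monday's | 1.7 M | 0.340 M | 5 mol% |  | 2.5 min |
| Thursday's | 1.7 M | 0.0800 M | 1.5 mol% |  | 2.5 min |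
| Sunday's | 1.7 M | 0.500 M | 3 mol% |  | 2.5 min |
| Tuesday's | 1.7 M | 0.340 M | 1.2 mol% |  | 2.5 min |

| run | time / min | target / % |
|---|---|---|
| south-east | 0.667 | 38 |
| south-east | 1.33 | 46 |
| south-east | 2.00 | 49 |
| south-east | 2.50 | 47 |
| south | 0.667 | 34 |
| south | 1.33 | 41 |
| south | 2.00 | 39 |
| south | 2.50 | 38 |
| north-east | 0.200 | 12 |
| north-east | 0.500 | 21 |
| north-east | 1.00 | 31 |
| north-east | 2.50 | 37 |

(standard deviation of a reading: 2 percentage points)

* the flasks by amount of target, in percent of the starting material charged, highest first, at 2.5 min (Wednesday's / Monday's / Thursday's / Sunday's / Tuesday's)
* the amount of target, in percent of the starting material charged of the flask you put first, at 2.5 min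
* the amount of target, in percent of the starting material charged of the flask you put last, at 2.5 min

- the earlier runs were read with a standard deviation of 2 percentage points
- steps thought possible: starting material + protic impurity -> quenched substrate; starting material + free catalyst -> catalyst intermediate A; catalyst intermediate B <-> free catalyst + target; catalyst intermediate A -> catalyst intermediate B; target + free catalyst <-> isomer of the product + free catalyst

- The bench rule is to count what the quench cannot take. Protic impurity, the limiting reagent of the quench, consumes starting material one to one, so define the left fraction as one minus impurity charge over starting-material charge; for Sunday's it is 70.6 %.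
- In the south run the left fraction is 80.6 %, and the last reading puts target at 47.2 % of that, so take target as about half of the left fraction once the curve has flattened.
- That gives 37.7 % for Monday's and 33.3 % for Sunday's, whose catalyst dose, loading times charge times time, equals that of the north-east run at its last reading.
- The rule stops where the dose falls short. Tuesday's dose over the north-east dose at 1.00 min is 1.00, with the same left fraction, so read Tuesday's as 31 %.
- That north-east reading leaves 16.2 % of the climb to go. Raise this fraction to the dose ratio: Thursday's ratio is 1.25, which gives 40.3 %, just 2.6 percentage points above Monday's, close to the scatter of 2 points.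
- Wednesday's ratio is 0.980. Its left fraction of 37.5 % gives a plateau of 17.7 % and 14.7 % at the asked time, but this is shaky: its impurity is 62.5 % of the starting material charged, more than in any earlier run.
- The forecast gives Thursday's > Monday's > Sunday's > Tuesday's > Wednesday's, with 40 % on top and 23 % at the bottom, starting from “Target plateaus near half the unquenched substrate”. The order matches this reckoning, but its low value is higher than the 14.7 % reckoned here.
- The simulation gives Thursday's > Monday's > Sunday's > Tuesday's > Wednesday's, with 40.8 % on top and 21.8 % at the bottom.

    starting material + protic impurity → quenched substrate (k = 0.122 M⁻¹ s⁻¹)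
    starting material + free catalyst → catalyst intermediate A (k = 0.314 M⁻¹ s⁻¹)
    catalyst intermediate B ⇌ free catalyst + target (K = 1.16 M, k = 4.23 s⁻¹)
    catalyst intermediate A → catalyst intermediate B (k = 5.89 s⁻¹)
    target + free catalyst ⇌ isomer of the product + free catalyst, rate k5*[free catalyst]*[target] forward; the back reaction follows from the equilibrium constant (K = 1.30, k = 0.198 M⁻¹ s⁻¹)

- Thursday's is far from rest: at 2.5 min it holds 42.9 % starting material and 11.0 % isomer of the product. At 25.0 min, ten times the asked time, Thursday's holds 0.0641 % starting material, 53.3 % isomer of the product and 41.3 % target. At 25.0 min Wednesday's quenched substrate is 60.2 %, against the 62.5 % that one minus its left fraction gives. One minus Sunday's left fraction is 29.4 %, and Sunday's quenched substrate stands at 29.4 % at 2.5 min and 29.4 % at 25.0 min. Sunday's target drops from 35.8 % at 2.5 min to 30.3 % at 25.0 min.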